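**Retrosynthetic overview**

- Feature: in ring A (benzene; C1 aroyl carbon, C2–OH, C3–CH2 of the 4-methylpentyl chain, C4–OH) the carbon substituent on C3 lies between the two C–O bonds. The C3–C and C4–O bonds are therefore made in one operation, by adding the C=O of DMF across a C3≡C4 aryne whose C2–OMe neighbour fixes the orientation.
- Late disconnections: two O–CH3 bonds (BBr3), C4'–Cl and C5'–Cl of ring B (pyrrole), the ketone C–C2' bond (2-pyridyl thioester plus pyrrolylmagnesium bromide), and the chain C=C bond (Wittig olefination of the C3 aldehyde, then hydrogenation).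
- Aryne precursor: 2-bromoresorcinol is carboxylated at C1 and the acid is carried as its tert-butyl ester, because a methyl ester would compete for n-BuLi. The chelated C2–OH allows the two oxygens to be told apart. Bromine–lithium exchange with retro-Brook silyl shift and triflation then gives the ortho-silylaryl triflate.
- Rings: none is built. Ring A comes from 2-bromoresorcinol and ring B from pyrrole; the only ring closed on the way is a transient benzoxete in the key step.

Key step: step 7

Remark on the chemistry: the target has no stereocentre. The Wittig alkene is expected as a Z-rich mixture of double-bond isomers and is drawn as the Z isomer; both isomers give the same alkane on hydrogenation.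

**Route**

Step 1
Reactants: 1 2-bromoresorcinol (2-bromobenzene-1,3-diol)
Product: 2 3-bromo-2,4-dihydroxybenzoic acid
Conditions: KHCO3 (5 equiv), H2O, CO2 (1 atm), 100 °C; then aq HCl, 0 °C
Reagents that add atoms: potassium hydrogencarbonate [K+].OC([O-])=O; carbon dioxide O=C=O (kept over the mixture, in equilibrium with the hydrogencarbonate)
Why: Kolbe–Schmitt carboxylation of the electron-rich resorcinolate takes place ortho to one hydroxyl and para to the other; C4 and C6 of 1 are equivalent and C2 is blocked by bromine, so a single acid with the C1/C2/C3/C4 pattern CO2H/OH/Br/OH should result.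

Step 2
Reactants: 2 3-bromo-2,4-dihydroxybenzoic acid
Product: 3 tert-butyl 3-bromo-2,4-dihydroxybenzoate
Conditions: O-tert-butyl-N,N'-diisopropylisourea (2.5 equiv), THF, rt to 40 °C
Reagents that add atoms: O-tert-butyl-N,N'-diisopropylisourea CC(C)NC(=NC(C)C)OC(C)(C)C
Why: Isourea esterification: only the carboxylic acid is acidic enough to protonate the isourea and take over its tert-butyl group, so both phenols stay free, and the bulky ester is what later lets the C3 bromide be lithiated without attack at the carboxyl carbon.

Step 3
Reactants: 3 tert-butyl 3-bromo-2,4-dihydroxybenzoate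
Product: 4 tert-butyl 3-bromo-2-hydroxy-4-(prop-2-en-1-yloxy)benzoate
Conditions: allyl bromide (1.05 equiv), K2CO3 (1.1 equiv), acetone, rt
Reagents that add atoms: allyl bromide C=CCBr
Why: Williamson etherification with one equivalent of base and halide goes to the more acidic, unchelated C4–OH, because the C2–OH is held in a hydrogen bond to the ester carbonyl and is flanked on both sides.

Step 4
Reactants: 4 tert-butyl 3-bromo-2-hydroxy-4-(prop-2-en-1-yloxy)benzoate
Product: 5 tert-butyl 3-bromo-2-methoxy-4-(prop-2-en-1-yloxy)benzoate
Conditions: MeI (3 equiv), K2CO3 (2 equiv), acetone, reflux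
Reagents that add atoms: iodomethane CI
Why: Williamson methylation under forcing conditions (excess MeI, heat) breaks the chelate and caps the only remaining hydroxyl; allyl ether, bromide and tert-butyl ester are inert to K2CO3.

Step 5
Reactants: 5 tert-butyl 3-bromo-2-methoxy-4-(prop-2-en-1-yloxy)benzoate
Product: 6 tert-butyl 3-bromo-4-hydroxy-2-methoxybenzoate
Conditions: Pd(PPh3)4 (3 mol %), morpholine (5 equiv), THF, rt
Reagents that add atoms: none
Why: Tsuji–Trost deallylation: zerovalent palladium ionises the allyl aryl ether to a π-allyl complex that morpholine intercepts, while the doubly ortho-substituted C–Br bond is not expected to add oxidatively at room temperature and the methyl ether and ester are untouched.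

Step 6
Reactants: 6 tert-butyl 3-bromo-4-hydroxy-2-methoxybenzoate
Product: 10 tert-butyl 2-methoxy-3-(trimethylsilyl)-4-(trifluoromethylsulfonyloxy)benzoate, via silyl ether 7 (not isolated), via aryllithium 8 (not isolated), via lithium phenoxide 9 (not isolated)
Conditions: HN(SiMe3)2, THF, 70 °C, then evaporation; n-BuLi (1.1 equiv), THF, −100 to −80 °C; Tf2O (1.2 equiv), −100 to −78 °C; aq NaHCO3
Reagents that add atoms: hexamethyldisilazane C[Si](C)(C)N[Si](C)(C)C; trifluoromethanesulfonic anhydride O=S(=O)(OS(=O)(=O)C(F)(F)F)C(F)(F)F
Why: Silylation of the phenol, fast low-temperature bromine–lithium exchange at the C3 bromide flanked by two oxygen substituents (the bulky tert-butyl ester is not attacked at −100 °C), immediate 1,3-O→C silyl shift of 8 (retro-Brook rearrangement, driven by formation of the phenoxide) and O-triflation of 9 make up the standard one-flask sequence to ortho-silylaryl triflates.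

Step 7
Reactants: 10 tert-butyl 2-methoxy-3-(trimethylsilyl)-4-(trifluoromethylsulfonyloxy)benzoate; 11 N,N-dimethylformamide
Product: 15 tert-butyl 3-formyl-4-hydroxy-2-methoxybenzoate, via aryne 12 (not isolated), via benzoxete 13 (not isolated), via quinone methide 14 (not isolated)
Conditions: CsF (3 equiv), dry DMF (solvent), rt to 50 °C; then H2O, rt
Reagents that add atoms: N,N-dimethylformamide CN(C)C=O; water O
Why: Fluoride attacks the C3 silicon of 10 and triflate leaves from C4 to give aryne 12, the carbonyl oxygen of DMF adds to C4, and the C3 aryl anion so formed collapses on the O-bound iminium carbon to give benzoxete 13. This four-membered ring is the only ring closed (4-exo-trig, overall a formal [2+2] addition across C=O) and it does not persist, because electrocyclic opening gives the aminomethylene ortho-quinone methide 14, which water converts into the C3 aldehyde and the C4 phenol with release of dimethylamine. The closest known reaction type is the insertion of fluoride-generated arynes, 3-methoxybenzyne among them, into the C=O bond of formamides to give salicylaldehydes. No stereocentre remains in 15, since the aminal carbon of 13 is transient. The step needs regioselectivity: the inductively withdrawing C2 methoxy group distorts the aryne so that C4 is the more electrophilic terminus and the negative charge builds up at C3 next to the C–O bond, and the C1 ester, para to C4 and meta to C3, acts in the same sense. Chemoselectivity rests on DMF being the solvent, so that it outcompetes fluoride for the aryne, and on keeping water out until 10 is used up, so that no phenoxide is present to be arylated.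

Step 8
Reactants: 15 tert-butyl 3-formyl-4-hydroxy-2-methoxybenzoate
Product: 16 tert-butyl 3-formyl-2,4-dimethoxybenzoate
Conditions: MeI (2 equiv), K2CO3 (1.5 equiv), acetone, reflux
Reagents that add atoms: iodomethane CI
Why: Williamson methylation of the C4 phenol (hydrogen-bonded to the new aldehyde, hence heat) removes the acidic proton before the ylide step and gives two methyl ethers that can be cleaved together at the end.

Step 9
Reactants: 16 tert-butyl 3-formyl-2,4-dimethoxybenzoate; 17 (3-methylbutyl)triphenylphosphonium bromide
Product: 19 tert-butyl 2,4-dimethoxy-3-[(1Z)-4-methylpent-1-en-1-yl]benzoate, via ylide 18 (not isolated)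
Conditions: 17 (1.3 equiv), NaN(SiMe3)2 (1.25 equiv), THF, 0 °C; then 16, −78 °C to rt
Reagents that add atoms: (3-methylbutyl)triphenylphosphonium bromide CC(C)CC[P+](c1ccccc1)(c1ccccc1)c1ccccc1.[Br-]
Why: Wittig olefination with a non-stabilised ylide is little affected by the two ortho methoxy groups of the aldehyde and leaves the tert-butyl ester alone; the double-bond geometry (Z favoured under kinetic control) is irrelevant because the alkene is reduced next.

Step 10
Reactants: 19 tert-butyl 2,4-dimethoxy-3-[(1Z)-4-methylpent-1-en-1-yl]benzoate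
Product: 20 tert-butyl 2,4-dimethoxy-3-(4-methylpentyl)benzoate
Conditions: H2 (1 atm), 10% Pd/C, EtOAc, rt
Reagents that add atoms: none
Why: Heterogeneous catalytic hydrogenation saturates the styrene-type double bond; aryl ethers and ester are inert and no halogen is present at this stage.

Step 11
Reactants: 20 tert-butyl 2,4-dimethoxy-3-(4-methylpentyl)benzoate
Product: 21 2,4-dimethoxy-3-(4-methylpentyl)benzoic acid
Conditions: CF3CO2H, CH2Cl2, 0 °C to rt
Reagents that add atoms: none
Why: Acidolysis of the tert-butyl ester (E1 loss of isobutene) frees the acid without base and without touching the methyl ethers.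

Step 12
Reactants: 21 2,4-dimethoxy-3-(4-methylpentyl)benzoic acid
Product: 22 S-(pyridin-2-yl) 2,4-dimethoxy-3-(4-methylpentyl)benzenecarbothioate
Conditions: 2,2'-dipyridyl disulfide (1.2 equiv), PPh3 (1.2 equiv), toluene, rt
Reagents that add atoms: 2,2'-dipyridyl disulfide c1ccc(SSc2ccccn2)nc1
Why: Mukaiyama redox condensation: the phosphonium species formed from PPh3 and the disulfide activates the carboxylate, and pyridine-2-thiolate is acylated to give a storable active thioester.

Step 13
Reactants: 22 S-(pyridin-2-yl) 2,4-dimethoxy-3-(4-methylpentyl)benzenecarbothioate; 23 pyrrole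
Product: 25 [2,4-dimethoxy-3-(4-methylpentyl)phenyl](1H-pyrrol-2-yl)methanone, via pyrrolylmagnesium bromide 24 (not isolated)
Conditions: 23 (2.5 equiv), EtMgBr (2.4 equiv), THF, 0 °C to rt; then 22, −78 °C; aqueous work-up
Reagents that add atoms: pyrrole c1cc[nH]c1
Why: C-Acylation of a pyrrolyl Grignard reagent: magnesium is chelated by the pyridine nitrogen and the thioester carbonyl, which delivers the acyl group to C2 of the ambident pyrrolyl anion rather than to nitrogen, and the deprotonated product resists a second addition.

Step 14
Reactants: 25 [2,4-dimethoxy-3-(4-methylpentyl)phenyl](1H-pyrrol-2-yl)methanone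
Product: 27 (4,5-dichloro-1H-pyrrol-2-yl)[2,4-dimethoxy-3-(4-methylpentyl)phenyl]methanone, via monochloride 26 (not isolated)
Conditions: SO2Cl2 (2.05 equiv), CH2Cl2, 0 °C to rt, dark
Reagents that add atoms: sulfuryl chloride O=S(=O)(Cl)Cl
Why: Electrophilic aromatic chlorination: even with the acyl group the pyrrole (ring B) is the more nucleophilic ring, the first chlorine goes mainly to C4' and the second to the free α-position C5', while ring A is deactivated by the ketone and exclusion of light suppresses radical chlorination of the side chain.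

Step 15
Reactants: 27 (4,5-dichloro-1H-pyrrol-2-yl)[2,4-dimethoxy-3-(4-methylpentyl)phenyl]methanone
Product: 28 (4,5-dichloro-1H-pyrrol-2-yl)[2,4-dihydroxy-3-(4-methylpentyl)phenyl]methanone (target)
Conditions: BBr3 (5 equiv), CH2Cl2, −78 °C to rt; then H2O
Reagents that add atoms: none
Why: Lewis acid ether cleavage with BBr3: each methyl ether is complexed and demethylated by bromide (SN2 at methyl), the C2 ether assisted by chelation to the ketone; C–Cl bonds, NH and ketone survive, and hydrolysis of the aryl borates gives the target.

**Compound list**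

1 | 2-bromoresorcinol | Oc1cccc(O)c1Br | starting material
2 | 3-bromo-2,4-dihydroxybenzoic acid | OC(=O)c1ccc(O)c(Br)c1O | intermediate
3 | tert-butyl 3-bromo-2,4-dihydroxybenzoate | CC(C)(C)OC(=O)c1ccc(O)c(Br)c1O | intermediate
4 | tert-butyl 3-bromo-2-hydroxy-4-(prop-2-en-1-yloxy)benzoate | C=CCOc1ccc(C(=O)OC(C)(C)C)c(O)c1Br | intermediate
5 | tert-butyl 3-bromo-2-methoxy-4-(prop-2-en-1-yloxy)benzoate | C=CCOc1ccc(C(=O)OC(C)(C)C)c(OC)c1Br | intermediate
6 | tert-butyl 3-bromo-4-hydroxy-2-methoxybenzoate | COc1c(C(=O)OC(C)(C)C)ccc(O)c1Br | intermediate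
7 | tert-butyl 3-bromo-2-methoxy-4-(trimethylsilyloxy)benzoate | COc1c(C(=O)OC(C)(C)C)ccc(O[Si](C)(C)C)c1Br | intermediate
8 | tert-butyl 3-lithio-2-methoxy-4-(trimethylsilyloxy)benzoate | COc1c(C(=O)OC(C)(C)C)ccc(O[Si](C)(C)C)c1[Li] | intermediate
9 | lithium 4-(tert-butoxycarbonyl)-3-methoxy-2-(trimethylsilyl)phenoxide | COc1c(C(=O)OC(C)(C)C)ccc([O-])c1[Si](C)(C)C.[Li+] | intermediate
10 | tert-butyl 2-methoxy-3-(trimethylsilyl)-4-(trifluoromethylsulfonyloxy)benzoate | COc1c(C(=O)OC(C)(C)C)ccc(OS(=O)(=O)C(F)(F)F)c1[Si](C)(C)C | intermediate
11 | N,N-dimethylformamide | CN(C)C=O | starting material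
12 | tert-butyl 3,4-didehydro-2-methoxybenzoate (aryne) | COC1=C(C(=O)OC(C)(C)C)C=CC#C1 | intermediate
13 | tert-butyl 2-(dimethylamino)-3-methoxy-2H-benzo[b]oxete-4-carboxylate | COc1c(C(=O)OC(C)(C)C)ccc2OC(N(C)C)c12 | intermediate
14 | tert-butyl 3-[(dimethylamino)methylidene]-2-methoxy-4-oxocyclohexa-1,5-diene-1-carboxylate | COC1=C(C(=O)OC(C)(C)C)C=CC(=O)C1=CN(C)C | intermediate
15 | tert-butyl 3-formyl-4-hydroxy-2-methoxybenzoate | COc1c(C(=O)OC(C)(C)C)ccc(O)c1C=O | intermediate
16 | tert-butyl 3-formyl-2,4-dimethoxybenzoate | COc1ccc(C(=O)OC(C)(C)C)c(OC)c1C=O | intermediate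
17 | (3-methylbutyl)triphenylphosphonium bromide | CC(C)CC[P+](c1ccccc1)(c1ccccc1)c1ccccc1.[Br-] | starting material
18 | (3-methylbutylidene)triphenylphosphorane | CC(C)CC=P(c1ccccc1)(c1ccccc1)c1ccccc1 | intermediate
19 | tert-butyl 2,4-dimethoxy-3-[(1Z)-4-methylpent-1-en-1-yl]benzoate | COc1ccc(C(=O)OC(C)(C)C)c(OC)c1/C=C\CC(C)C | intermediate
20 | tert-butyl 2,4-dimethoxy-3-(4-methylpentyl)benzoate | COc1ccc(C(=O)OC(C)(C)C)c(OC)c1CCCC(C)C | intermediate
21 | 2,4-dimethoxy-3-(4-methylpentyl)benzoic acid | COc1ccc(C(=O)O)c(OC)c1CCCC(C)C | intermediate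
22 | S-(pyridin-2-yl) 2,4-dimethoxy-3-(4-methylpentyl)benzenecarbothioate | COc1ccc(C(=O)Sc2ccccn2)c(OC)c1CCCC(C)C | intermediate
23 | pyrrole | c1cc[nH]c1 | starting material
24 | (pyrrol-1-yl)magnesium bromide | Br[Mg]n1cccc1 | intermediate
25 | [2,4-dimethoxy-3-(4-methylpentyl)phenyl](1H-pyrrol-2-yl)methanone | COc1ccc(C(=O)c2ccc[nH]2)c(OC)c1CCCC(C)C | intermediate
26 | (4-chloro-1H-pyrrol-2-yl)[2,4-dimethoxy-3-(4-methylpentyl)phenyl]methanone | COc1ccc(C(=O)c2cc(Cl)c[nH]2)c(OC)c1CCCC(C)C | intermediate
27 | (4,5-dichloro-1H-pyrrol-2-yl)[2,4-dimethoxy-3-(4-methylpentyl)phenyl]methanone | COc1ccc(C(=O)c2cc(Cl)c(Cl)[nH]2)c(OC)c1CCCC(C)C | intermediate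
28 | (4,5-dichloro-1H-pyrrol-2-yl)[2,4-dihydroxy-3-(4-methylpentyl)phenyl]methanone | CC(C)CCCc1c(O)ccc(C(=O)c2cc(Cl)c(Cl)[nH]2)c1O | target

**Step count**

Total step count: 15.
Longest linear sequence: 15 steps (1 to 28). DMF 11, phosphonium salt 17 and pyrrole 23 are bought and enter directly.

**Steps most likely to fail**

1. Step 7 (aryne insertion).
   - What may go wrong: fluoride may cleave the S–O bond of the triflate. Protodesilylation may outrun elimination. The aryne may be intercepted by fluoride or by traces of amine. The quinone methide may add a second aryne before the water quench.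
   - Fallback: it sets out from phenol 6 and comes back at 20. O-Methylation of 6 (MeI, K2CO3, acetone, reflux) should give tert-butyl 3-bromo-2,4-dimethoxybenzoate F1. Hydroboration of 4-methylpent-1-ene with 9-borabicyclo[3.3.1]nonane in THF gives 9-(4-methylpentyl)-9-borabicyclo[3.3.1]nonane F2. A B-alkyl Suzuki–Miyaura coupling of F1 with F2 (Pd(OAc)2, SPhos, K3PO4, THF/H2O, 65 °C) puts the whole chain on C3 and gives 20 directly, so steps 6 to 10 are not needed.

2. Step 6 (bromine–lithium exchange, silyl shift, triflation).
   - What may go wrong: n-BuLi may add to the ester carbonyl. The aryllithium may be protonated before the silyl group has migrated. The hindered phenoxide may be triflated incompletely.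
   - Fallback: it sets out from phenol 6 and comes back at 16, giving up silicon altogether. Bromide F1, made from 6 as described above, undergoes bromine–magnesium exchange with iPrMgCl·LiCl (THF, 0 °C to rt), a reagent that leaves a tert-butyl ester alone. This gives [3-(tert-butoxycarbonyl)-2,6-dimethoxyphenyl]magnesium chloride F3. Quenching with DMF 11 and aqueous acid work-up gives aldehyde 16.

3. Step 14 (dichlorination).
   - What may go wrong: chlorination may compete at C5 of the dialkoxy ring A or at C3' of the pyrrole. The reaction may stop at the monochloride stage or run on to a third chlorination.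
   - Fallback: it sets out from acid 21 and comes back at 27, bringing both chlorine atoms in with the pyrrole fragment. Protodecarboxylation of 21 (Ag2CO3 cat., AcOH, DMSO, 120 °C) gives 1,3-dimethoxy-2-(4-methylpentyl)benzene F4. Commercial 4,5-dichloro-1H-pyrrole-2-carboxylic acid with oxalyl chloride and catalytic DMF in CH2Cl2 gives 4,5-dichloro-1H-pyrrole-2-carbonyl chloride F5. Friedel–Crafts acylation of F4 with F5 (AlCl3, CH2Cl2, 0 °C) takes place ortho to one methoxy group and para to the other; the two such positions are equivalent, so 27 is the product.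

Further compounds
F1 | step 7 | tert-butyl 3-bromo-2,4-dimethoxybenzoate | COc1ccc(C(=O)OC(C)(C)C)c(OC)c1Br
F2 | step 7 | 9-(4-methylpentyl)-9-borabicyclo[3.3.1]nonane | CC(C)CCCB1C2CCCC1CCC2
F3 | step 6 | [3-(tert-butoxycarbonyl)-2,6-dimethoxyphenyl]magnesium chloride | COc1ccc(C(=O)OC(C)(C)C)c(OC)c1[Mg]Cl
F4 | step 14 | 1,3-dimethoxy-2-(4-methylpentyl)benzene | COc1cccc(OC)c1CCCC(C)C
F5 | step 14 | 4,5-dichloro-1H-pyrrole-2-carbonyl chloride | O=C(Cl)c1cc(Cl)c(Cl)[nH]1
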